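I wanted to know how much product stands after 10 h with 1.00 equiv, 3.00 equiv and 10.0 equiv of coupling partner, and whether more partner keeps paying.

the same everywhere: substrate 0.10 M
- autumn: coupling partner 0.77 equiv; run made earlier
- spring: coupling partner 7.9 equiv; run made earlier
- amber: coupling partner 1.00 equiv; time 10 h
- grey: coupling partner 3.00 equiv; time 10 h
- green: coupling partner 10.0 equiv; time 10 h

| run | time / h | product / % | substrate / % |
|---|---|---|---|
| autumn | 0.500 | 0.1 | 53.3 |
| autumn | 1.33 | 1.9 | 39.1 |
| autumn | 2.50 | 3.2 | 27.3 |
| autumn | 4.00 | 7.2 | 17.0 |
| autumn | 5.00 | 10.4 | 13.3 |
| autumn | 8.00 | 18.3 | 4.4 |
| spring | 0.500 | 0.1 | 7.1 |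
| spring | 1.00 | 1.3 | 7.9 |
| spring | 1.50 | 2.6 | 6.6 |
| spring | 2.50 | 6.6 | 6.6 |
| spring | 4.00 | 8.9 | 5.0 |
| spring | 8.00 | 15.7 | 1.6 |

(each reading ± 0.5 percentage points)

- amount of product at the end, in percent of the substrate charged for amber, grey, green, in this order
- how the row runs (rises, then falls / hardly changes / falls, then rises / falls all the way / rises all the way)

- "hardly changes" means that all values lie within two and a half points (for a concentration: within two and a half percent of the largest)

I began with one process. The first spring reading already shows substrate at 7.1 %, so I took this drop for a quick balance with an unseen held form. That reading gave 18.8 /M for K, the holding constant, which is held substrate over free substrate, divided by [coupling partner] free.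

free share = 1 / (1 + K × [coupling partner])

Amber was my zero of the scale: with one partner per substrate, free substrate equals free partner, and the free share is 51.1 %. Counting the partner net of what is held, grey has 19.5 % and green 5.56 %.

Then I added the slow loss. After the first reading, substrate decays at 0.199 /h in spring and 0.333 /h in autumn. Taking the first readings as free shares, I split these rates:

decay = free share × a + (held share) × h

This gave 0.290 /h for a − h, so h is 0.178 /h and a is 0.468 /h, with free substrate leaving faster than held. Autumn made more product by 8.00 h than spring, 18.3 % against 15.7 %, with spring having ten times the partner. So I took the free road as the one leading to product. Its share of the traffic, a selectivity factor, is: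

road share = a × free share / (a × free share + h × held share)

That is 73.3 % for amber, 38.9 % for grey and 13.4 % for green.

Last came the coupling itself, which needs partner. Autumn's late slope carries that run to 23.6 % at 10 h, and amber has slightly more partner. By this reckoning of my own I therefore expected amber a little above that, grey below its road share, green near its road share, and a row that rises, then falls.

The forecast, which is not this reckoning, gave 24 %, 26 % and 19 %, rises, then falls, with the note “the maximum is shallow”, so for green it stood higher than my road share by 5.6 percentage points.

The flasks gave 28.0 %, 33.6 % and 15.3 %: rises, then falls.

    intermediate B → decomposed reagent (k = 0.0150 /min)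
    substrate + coupling partner ⇌ intermediate A (K = 14.0 /M, k = 0.790 /M/min)
    coupling partner + intermediate B ⇌ intermediate D (K = 4.00 /M, k = 0.350 /M/min)
    intermediate A → intermediate B (k = 0.00240 /min)
    coupling partner + intermediate C → product (k = 0.0200 /M/min)
    substrate → intermediate C (k = 0.00700 /min)

With the partner left at 10.0 h, the holding constant gives green a free share of 5.68 %, while substrate over substrate plus intermediate A stands at 7.43 %. Amber gives 52.1 % against 57.9 %. Green's held substrate still fed its product: with the reverse step, intermediate A to substrate + coupling partner, taken away, green made 0.925 % instead of 15.3 %.

The runs stem from a simulated flask for substances that don't exist; the scatter is artificial.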